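You cannot reach 20% conversion in this flask without spending partner, and if each turnover takes one partner, the amount spent is the same whichever hand of substrate reacts.

| flask | left-handed substrate | right-handed substrate | partner | free catalyst | remark |
|---|---|---|---|---|---|
| amber | 0.020 M | 0.020 M | 1 equiv | 0.3 mol% | run made earlier |
| flask | 0.020 M | 0.020 M | 1.00 equiv | 0.2 mol% |  |

amber run (percent of the left-handed substrate and right-handed substrate together charged)

| time / s | left-handed product / % | left-handed substrate / % |
|---|---|---|
| 10.0 | 18.3 | 31.9 |
| 15.0 | 23.8 | 27.2 |
| 25.0 | 28.1 | 20.6 |
| 30.0 | 29.9 | 19.6 |
| 40.0 | 32.6 | 18.1 |
| 50.0 | 34.1 | 17.2 |

(scatter of a reading: 0.5 percentage points)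

- free catalyst is single-handed; left-handed substrate and right-handed substrate are mirror images of each other, charged as a racemate, each of them at the stated concentration
- no earlier run changes the charge of free catalyst; that part of a forecast is a guess
- no earlier run changes the charge of partner; that part of a forecast is a guess

- apparent order in partner when 20% of the left-handed substrate and right-handed substrate together are converted (percent change of the rate of making left-handed product for one percent more partner charged)
- apparent order in free catalyst when 20% of the left-handed substrate and right-handed substrate together are converted (percent change of the rate of making left-handed product for one percent more free catalyst charged)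

Conversion counts both substrates, each charged at 0.020 M. Partner is counted on the left-handed substrate alone, so c(partner) starts at 0.020 M too. It is the limiting reagent.

  spent = 2 × 20% × 0.020 M = 0.00800 M
  left = 0.020 M − 0.00800 M = 0.0120 M
  charge / left = 0.020 M / 0.0120 M = 1.67

Now add a percent more partner. The amount spent at the mark stays the same, so the relative growth of the partner left is 1.67 times the relative growth of the charge. Call this ratio of charge to partner left at the mark the leverage. If the rate is first order in partner left and the other concentrations at the mark stay as they are, the order you were asked for equals the leverage.

But is it first order? The amber run does not say: no earlier run changes the charge of partner. Let n be the percent change of rate per percent change of partner left, with earlier arrival at the mark counted in. Then: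

  order in partner = n × leverage

The readings do not give n. I take it between 0.5 and 1, which puts the order between 0.835 and 1.67. I commit to the middle, 1.25. Free catalyst has no such leverage from conversion, so I put its order above 1, in case catalyst is lost with time and earlier arrival saves some of it.

The forecast says 1.4 for partner, higher than my figure, and 1.25 for free catalyst: “I hedge between these values”.

The flask gives 1.3 for partner and 1.2 for free catalyst.

    free catalyst + right-handed substrate ⇌ catalyst intermediate B (K = 210 M⁻¹, k = 5200 M⁻¹ s⁻¹)
    partner + catalyst intermediate B → free catalyst + right-handed product (k = 380 M⁻¹ s⁻¹)
    free catalyst + left-handed substrate ⇌ catalyst intermediate A (K = 100 M⁻¹, k = 7300 M⁻¹ s⁻¹)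
    free catalyst → spent catalyst (k = 0.0600 s⁻¹)
    partner + catalyst intermediate A → free catalyst + left-handed product (k = 5800 M⁻¹ s⁻¹)

At 0.205 min, the mark, catalyst intermediate B, the resting state there, holds 56.4% of the catalyst. Dividing the flask's 1.3 by the leverage 1.67 gives n = 0.778, below 1.

The numbers in the tables were computed with made-up constants; the scatter is artificial.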